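(Its constants are invented; the flask was simulated.)

The pitfall in this flask is to book the over-reaction to G.X.G against the whole of the X.G made, when G meets dissolved X.G and E stands aside as solid.

    E ⇌ X.G, rate k1*(cs1 - [X.G]) while solid is left; crystals form when [X.G] > cs1 (cs1 = 31 mM, k1 = 0.0013 s⁻¹)
    D ⇌ G, rate k2*(csat - [G]) (k2 = 0.021 s⁻¹, csat = 13 mM)
    X + G → X.G (k3 = 0.049 M⁻¹ s⁻¹)
    G + X.G → G.X.G (k4 = 0.033 M⁻¹ s⁻¹)

X 0.20 M; D 13 mM (held); time 2.0 h

- what is said of X.G includes E
- E is a solid; its amount is given per volume of the solution
- at the start none of G is dissolved
- run time (flask): 2.0 h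

1. the X.G and E together standing at 2.0 h, as a percentage of the X charged
2. the change that raises the amount of X.G and E together at 2.0 h, in percent of the X charged most ("none" if none brings more than 2 percentage points) (Tuesday's / Sunday's / Saturday's / Thursday's / none)
3. amount of X.G and E together at 2.0 h, in percent of the X charged, after Tuesday's

- Tuesday's: doubling the dissolution coefficient of step 1, all else as stated
- Sunday's: doubling the transfer coefficient of step 2, all else as stated
- Saturday's: doubling the solubility in step 1, all else as stated
- Thursday's: doubling the saturation concentration of D, all else as stated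

G is the concentration that sets the order of both steps. Its transfer coefficient 0.021 s⁻¹ is larger than the pull of the charged X, 0.00980 s⁻¹, so G, none at the start, soon stands between 8.86 mM, its balance against the full charge, and 13 mM, and the two steps that use G are pseudo-first-order, one in X and the other in dissolved X.G. My own ledger takes G at 13 mM and dissolved X.G at its solubility while crystals stand. The loss is then steady, and L, the share of the charge passing to G.X.G per hour with crystals present, follows from the rate constant, G, the solubility and the charge:

L = 0.033 M⁻¹ s⁻¹ × 13 mM × 31 mM / 0.20 M = 0.239 h⁻¹

The charged X, the limiting reagent, is then booked at 2.0 h: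

X left: exp(−0.049 M⁻¹ s⁻¹ × 13 mM × 2.0 h) = 1.02 %

G.X.G: L × 2.0 h = 47.8 %

X.G and E, the remainder: 51.1 %

The solubility is worth 15.5 % of the charge, less than this remainder, so crystals still stand and the books close. Saturday's and Thursday's raise L, and Sunday's brings G nearer 13 mM. Tuesday's leaves L as it is but holds dissolved X.G nearer its solubility, so my choice is Tuesday's, with a rise over y whose size the ledger cannot give.

The forecast gives 48 %, Tuesday's and 53 %, on the ground that “Faster crystal exchange (Tuesday's) keeps dissolved X.G lower”.

The flask gives 49.1 %, with Tuesday's best at 4.1 percentage points, which brings 53.3 %. It holds 48.8 % as G.X.G at 2.00 h, against 47.8 % booked, while the half-life of dissolved X.G by the over-reaction, 0.58 h at 0.539 h, is shorter than the run of 2.0 h.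

Read at 5.0 h, the same flask would owe L × 5.0 h = 120 %, more than the charge. So the ledger ends the crystals at 3.53 h and lets the dissolved rest decay to 1.60 %. That neighbour reads 3.58 % of X.G, with E at 0 % and G.X.G at 96.4 %.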